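**Plan**
- Retrosynthesis, ring A numbered as benzene-1,2-diol (C1/C2 OH, C3 Br, C4 CH2Ar, C5 CH2OH, C6 H): the CH2OH oxygen is reconnected to the bridging CH2 carbon and the two C–OH bonds are traced back to C–B bonds. This gives a 1-aryl-1,3-dihydroisobenzofuran.
- The enabling feature is that ring A carries five contiguous substituents and that C4 (bridge) and C5 (CH2OH) are neighbours, so an O link between their side-chain carbons makes a five-membered ether fused to ring A. That bicycle is cut at three ring A C–C bonds (C4–C5, C2–C3, C1–C6) into an O-tethered 1,6-diyne with a bromoalkyne terminus plus bis(pinacolatoboryl)acetylene.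
- The diyne is cut at the ether O–CH2 bond and at the carbinol C–alkyne bond, back to ring B as a protected 3-bromo-4,5-dihydroxybenzaldehyde, ethynylmagnesium bromide and propargyl bromide.
- Forward: ring B is bought; the chain is joined by Grignard addition, alkyne bromination and O-propargylation; the dihydrofuran ring and ring A form together in the cyclotrimerisation; the dihydrofuran is then opened reductively and the C–B bonds are oxidised.
- Stereochemistry: the target is achiral. The one stereocentre on the way (carbinol carbon, later C1 of the dihydroisobenzofuran) is carried as a racemate and becomes CH2 in step 6.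

Key step: step 5

Assumption: 3-bromo-4,5-dihydroxybenzaldehyde and bis(pinacolatoboryl)acetylene are taken as catalogue compounds. Ring B is carried as its bis-MOM ether so that no Lewis-acid dealkylation has to be run on the ionisable 4-hydroxybenzylic alcohol of the target. "Pinacolatoboryl" means 4,4,5,5-tetramethyl-1,3,2-dioxaborolan-2-yl; dihydroisobenzofuran numbering is O2, C1 (aryl-bearing), C3 (CH2), C3a, C4–C7, C7a.

**Route**

Step 1
Reactants: 1 3-bromo-4,5-dihydroxybenzaldehyde
Product: 2 3-bromo-4,5-bis(methoxymethoxy)benzaldehyde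
Conditions: MOMCl (2.6 equiv), i-Pr2NEt (3.5 equiv), CH2Cl2, 0 °C to rt
Reagents that add atoms: chloromethyl methyl ether, COCCl
Why: Base-mediated O-alkylation of both phenols (Williamson type) should give the bis-MOM ether, which withstands the Grignard reagent, NaH and the ruthenium catalyst and is later lost under the acid that opens the ether ring.

Step 2
Reactants: 2 3-bromo-4,5-bis(methoxymethoxy)benzaldehyde; 3 ethynylmagnesium bromide
Product: 4 racemic 1-[3-bromo-4,5-bis(methoxymethoxy)phenyl]prop-2-yn-1-ol
Conditions: HC≡CMgBr (0.5 M in THF, 1.3 equiv), THF, 0 °C; aq. NH4Cl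
Reagents that add atoms: none
Why: Grignard 1,2-addition of the acetylide to the aldehyde should give the propargylic alcohol; the new carbinol centre forms as a racemate, which suffices because it becomes CH2 in step 6.

Step 3
Reactants: 4 racemic 1-[3-bromo-4,5-bis(methoxymethoxy)phenyl]prop-2-yn-1-ol
Product: 5 racemic 3-bromo-1-[3-bromo-4,5-bis(methoxymethoxy)phenyl]prop-2-yn-1-ol
Conditions: NBS (1.1 equiv), AgNO3 (10 mol%), acetone, rt, dark
Reagents that add atoms: N-bromosuccinimide, O=C1CCC(=O)N1Br
Why: Silver-acetylide-mediated electrophilic bromination of the terminal alkyne C–H (NBS/AgNO3) is neutral and fast at room temperature, so the carbinol, the MOM acetals and the arene should be untouched.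

Step 4
Reactants: 5 racemic 3-bromo-1-[3-bromo-4,5-bis(methoxymethoxy)phenyl]prop-2-yn-1-ol; 6 propargyl bromide
Product: 7 racemic 1-bromo-3-[3-bromo-4,5-bis(methoxymethoxy)phenyl]-3-(prop-2-yn-1-yloxy)prop-1-yne
Conditions: NaH (1.2 equiv), THF, 0 °C; then 6 (1.5 equiv), Bu4NI (cat.), 0 °C to rt
Reagents that add atoms: none
Why: Williamson etherification of the secondary alkoxide with the reactive propargylic bromide should give the unsymmetrical diyne; 1-bromoalkynes tolerate alkoxide and hydroxide at or below room temperature (they are routinely made with alkaline hypobromite), and brominating before this step is what differentiates the two alkyne termini.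

Step 5
Reactants: 7 racemic 1-bromo-3-[3-bromo-4,5-bis(methoxymethoxy)phenyl]-3-(prop-2-yn-1-yloxy)prop-1-yne; 8 bis(pinacolatoboryl)acetylene
Product: 9 racemic 7-bromo-1-[3-bromo-4,5-bis(methoxymethoxy)phenyl]-5,6-bis(pinacolatoboryl)-1,3-dihydroisobenzofuran
Conditions: Cp*RuCl(cod) (10 mol%), 8 (3 equiv), ClCH2CH2Cl, rt to 40 °C, 7 added slowly by syringe pump
Reagents that add atoms: none
Why: Oxidative cyclisation of the two tethered alkynes of 7 on the Cp*RuCl fragment (divalent ruthenium precatalyst) should give a bicyclic ruthenacycle in which the new bond between the two inner alkyne carbons (C3a–C7a) already closes the five-membered ether ring; coordination and insertion of 8 followed by reductive elimination then forms C4–C5 and C6–C7 and closes benzene ring A. The closest known reactions are Cp*RuCl(cod)-catalysed [2+2+2] cycloadditions of ether-tethered 1,6-diynes with alkynes, run separately with 1-halo-1,6-diynes (the alkynyl C–halogen bond ends as the aryl halide) and with alkynylboronates. Mode of closure: the dihydrofuran arises by metal-mediated C–C coupling within the 1,6-diyne, the benzene ring by formal [4+2] union of the metallacyclic diene with the third alkyne. No stereocentre is created and the existing carbinol centre stays racemic. The step needs chemoselectivity (cross-cyclotrimerisation over diyne self-reaction, no metal insertion into C–Br): excess 8 with slow addition of 7 keeps the diyne dilute, the bromine-capped terminus makes 7 a poor third partner for itself, and this ruthenium catalyst is chosen because it carries alkynyl halides through. Regiochemistry is fixed by the substrate, since the tether puts C1 and the CH2O carbon on adjacent ring carbons, the bromoalkyne terminus becomes C7 next to C1, and 8 is symmetrical.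

Step 6
Reactants: 9 racemic 7-bromo-1-[3-bromo-4,5-bis(methoxymethoxy)phenyl]-5,6-bis(pinacolatoboryl)-1,3-dihydroisobenzofuran
Product: 11 [3-bromo-2-(3-bromo-4,5-dihydroxybenzyl)-4,5-bis(pinacolatoboryl)phenyl]methanol, via MOM-free catechol phthalan 10 (not isolated)
Conditions: Et3SiH (6 equiv), CF3CO2H/CH2Cl2 (1:3), 0 °C to rt; aq. NaHCO3
Reagents that add atoms: none
Why: Acidolysis of the two aryl MOM acetals (the methoxymethyl cation being reduced by the silane to dimethyl ether) is expected to expose the ring B hydroxyl para to C1, after which the acid ionises the doubly benzylic C1–O bond and Et3SiH delivers hydride (ionic hydrogenation of a diarylmethyl ether), while the primary ArCH2–O bond on the boron-bearing, electron-poor ring A does not ionise and the racemic centre becomes CH2.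

Step 7
Reactants: 11 [3-bromo-2-(3-bromo-4,5-dihydroxybenzyl)-4,5-bis(pinacolatoboryl)phenyl]methanol
Product: 12 5-hydroxyisoavrainvilleol [3-bromo-4-(3-bromo-4,5-dihydroxybenzyl)-5-(hydroxymethyl)benzene-1,2-diol]
Conditions: H2O2 (30% aq., 6 equiv), NaHCO3, THF/H2O, 0 °C, Ar; then Na2S2O3, dilute HCl to pH 4
Reagents that add atoms: hydrogen peroxide, OO
Why: Ipso-oxidation of both aryl C–B bonds (boronate oxidation: hydroperoxide adds to boron, 1,2-aryl shift to oxygen, hydrolysis of the borate) should give the ring A catechol directly, with the weak base, low temperature, exclusion of air and reductive acidic quench limiting quinone formation.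

**Compound list**
1 | 3-bromo-4,5-dihydroxybenzaldehyde | O=Cc1cc(O)c(O)c(Br)c1 | starting material
2 | 3-bromo-4,5-bis(methoxymethoxy)benzaldehyde | COCOc1cc(C=O)cc(Br)c1OCOC | intermediate
3 | ethynylmagnesium bromide | C#C[Mg]Br | starting material
4 | racemic 1-[3-bromo-4,5-bis(methoxymethoxy)phenyl]prop-2-yn-1-ol | C#CC(O)c1cc(OCOC)c(OCOC)c(Br)c1 | intermediate
5 | racemic 3-bromo-1-[3-bromo-4,5-bis(methoxymethoxy)phenyl]prop-2-yn-1-ol | BrC#CC(O)c1cc(OCOC)c(OCOC)c(Br)c1 | intermediate
6 | propargyl bromide (3-bromoprop-1-yne) | BrCC#C | starting material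
7 | racemic 1-bromo-3-[3-bromo-4,5-bis(methoxymethoxy)phenyl]-3-(prop-2-yn-1-yloxy)prop-1-yne | BrC#CC(OCC#C)c1cc(OCOC)c(OCOC)c(Br)c1 | intermediate
8 | bis(pinacolatoboryl)acetylene | CC1(C)OB(OC1(C)C)C#CB1OC(C)(C)C(C)(C)O1 | starting material
9 | racemic 7-bromo-1-[3-bromo-4,5-bis(methoxymethoxy)phenyl]-5,6-bis(pinacolatoboryl)-1,3-dihydroisobenzofuran | COCOc1cc(cc(Br)c1OCOC)C1OCc2cc(B3OC(C)(C)C(C)(C)O3)c(B3OC(C)(C)C(C)(C)O3)c(Br)c21 | intermediate
10 | racemic 3-bromo-5-[7-bromo-5,6-bis(pinacolatoboryl)-1,3-dihydroisobenzofuran-1-yl]benzene-1,2-diol (not isolated) | Oc1cc(cc(Br)c1O)C1OCc2cc(B3OC(C)(C)C(C)(C)O3)c(B3OC(C)(C)C(C)(C)O3)c(Br)c21 | intermediate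
11 | [3-bromo-2-(3-bromo-4,5-dihydroxybenzyl)-4,5-bis(pinacolatoboryl)phenyl]methanol | OCc1cc(B2OC(C)(C)C(C)(C)O2)c(B2OC(C)(C)C(C)(C)O2)c(Br)c1Cc1cc(O)c(O)c(Br)c1 | intermediate
12 | 5-hydroxyisoavrainvilleol, 3-bromo-4-(3-bromo-4,5-dihydroxybenzyl)-5-(hydroxymethyl)benzene-1,2-diol | OCc1cc(O)c(O)c(Br)c1Cc1cc(O)c(O)c(Br)c1 | target

Total step count: 7. Longest linear sequence: 7 steps (1 to 12).

**Steps most likely to fail**

Step 5. Insertion of the hindered diboryl alkyne into the ruthenacycle may be too slow, so that the diyne is consumed by self-cyclotrimerisation and oligomerisation, or the metal may insert into the alkynyl C–Br bond. The fallback leaves the cycloaddition altogether, sets out from 1 and comes back at 12. Compound 1 would be O-methylated (MeI, K2CO3, DMF) to 3-bromo-4,5-dimethoxybenzaldehyde F1 and reduced (NaBH4, MeOH) to (3-bromo-4,5-dimethoxyphenyl)methanol F2. Friedel–Crafts self-benzylation of F2 (AlCl3, CH2Cl2, 0 °C, dilute, stopped at partial conversion) would follow, the benzylic cation of one molecule attacking the position para to the 5-methoxy group of a second; this is the head-to-tail mode by which veratryl alcohol condenses to cyclotriveratrylene. It should give [3-bromo-2-(3-bromo-4,5-dimethoxybenzyl)-4,5-dimethoxyphenyl]methanol F3, but higher oligomers are expected beside it, which is why this is only a reserve. BBr3 (CH2Cl2, −78 °C to rt) would then cleave the four methyl ethers and convert CH2OH into the benzylic bromide 3-bromo-4-(3-bromo-4,5-dihydroxybenzyl)-5-(bromomethyl)benzene-1,2-diol F4, which is hydrolysed in aqueous THF to 12.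

Step 6. The diarylmethyl C–O bond may ionise too slowly next to the electron-poor diboryl ring, long exposure to CF3CO2H may cause protodeboronation, and methoxymethyl cations may alkylate the freed catechol. The fallback reverses the order of the last two operations, sets out from 9 and comes back at 12. Compound 9 would first be oxidised (H2O2, NaHCO3, THF/H2O, 0 °C) to racemic 7-bromo-1-[3-bromo-4,5-bis(methoxymethoxy)phenyl]-1,3-dihydroisobenzofuran-5,6-diol F5. Its 5-hydroxyl is para to the ring carbon that bears C1, so brief treatment with Et3SiH and a small amount of CF3CO2H in CH2Cl2 at −20 to 0 °C should open the ring through a para-quinone methide and remove the MOM groups, giving 12. The reaction would have to be stopped early, because the new 4-hydroxybenzylic alcohol can be reduced further to a methyl group.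

Step 4. The alkoxide of 5 may fragment or attack the bromoalkyne (retro-alkynylation, addition at the C–Br carbon), or the base may isomerise the propargyl ether to an allene. The fallback makes the ether before the bromoalkyne exists, sets out from 4 and comes back at 7. Compound 4 would be O-alkylated (NaH, THF, 0 °C) with 3-bromo-1-(triisopropylsilyl)prop-1-yne to racemic [3-({1-[3-bromo-4,5-bis(methoxymethoxy)phenyl]prop-2-yn-1-yl}oxy)prop-1-yn-1-yl]tri(propan-2-yl)silane F6. NBS/AgNO3 in acetone would then brominate the only free terminal alkyne to give racemic [3-({3-bromo-1-[3-bromo-4,5-bis(methoxymethoxy)phenyl]prop-2-yn-1-yl}oxy)prop-1-yn-1-yl]tri(propan-2-yl)silane F7. Buffered Bu4NF/AcOH (THF, 0 °C) would remove the silyl group to give 7.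

**Further compounds**
F1 | step 5 | 3-bromo-4,5-dimethoxybenzaldehyde | COc1cc(C=O)cc(Br)c1OC
F2 | step 5 | (3-bromo-4,5-dimethoxyphenyl)methanol | COc1cc(CO)cc(Br)c1OC
F3 | step 5 | [3-bromo-2-(3-bromo-4,5-dimethoxybenzyl)-4,5-dimethoxyphenyl]methanol | OCc1cc(OC)c(OC)c(Br)c1Cc1cc(OC)c(OC)c(Br)c1
F4 | step 5 | 3-bromo-4-(3-bromo-4,5-dihydroxybenzyl)-5-(bromomethyl)benzene-1,2-diol | BrCc1cc(O)c(O)c(Br)c1Cc1cc(O)c(O)c(Br)c1
F5 | step 6 | racemic 7-bromo-1-[3-bromo-4,5-bis(methoxymethoxy)phenyl]-1,3-dihydroisobenzofuran-5,6-diol | COCOc1cc(cc(Br)c1OCOC)C1OCc2cc(O)c(O)c(Br)c21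
F6 | step 4 | racemic [3-({1-[3-bromo-4,5-bis(methoxymethoxy)phenyl]prop-2-yn-1-yl}oxy)prop-1-yn-1-yl]tri(propan-2-yl)silane | C#CC(OCC#C[Si](C(C)C)(C(C)C)C(C)C)c1cc(OCOC)c(OCOC)c(Br)c1
F7 | step 4 | racemic [3-({3-bromo-1-[3-bromo-4,5-bis(methoxymethoxy)phenyl]prop-2-yn-1-yl}oxy)prop-1-yn-1-yl]tri(propan-2-yl)silane | BrC#CC(OCC#C[Si](C(C)C)(C(C)C)C(C)C)c1cc(OCOC)c(OCOC)c(Br)c1
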